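## Structural features

The target 19 is an achiral, linear pentamer of oxygenated benzene rings A to E joined by four diaryl ether oxygens. It carries twelve free phenolic hydroxyls and no stereocentre, so no relation between neighbouring stereocentres has to be set. Every ether oxygen leaves its ring on the A side from C4, a carbon flanked by two oxygenated carbons, and enters the next ring at the open C1; each ether bond therefore has one di-ortho-substituted and one unhindered end. Ring A is a 2,4,6-trihydroxyphenyl end group, rings B to D are 3,5-dihydroxy-1,4-dioxygenated, and ring E is a 3,4,5-trihydroxyphenyl (pyrogallol-type) end group. The free polyphenol is the fragile part: ring E and the hydroquinone-type diethers oxidise readily in air under basic conditions, and the phloroglucinol-like rings are C-nucleophilic. The oxygens are therefore kept as methyl ethers to the last step and the final work-up is acidic and oxygen-free. The real difficulty is the four ether bonds, each between two electron-rich arenes and each with one crowded partner, for which no natural SNAr polarity exists. The key step uses the oxygen pattern of ring D: the oxygens on C1, C3 and C5 are those of a folded six-carbon chain oxygenated on alternate carbons, and the ring-E oxygen sits on C4 between the two hydroxylated carbons. Ring D is thus latent in a 4-aryloxy-2-pyrone whose C4 already holds the ring-C oxygen, whose ring oxygen and carbonyl oxygen become the C3 and C5 hydroxyls, and whose exocyclic aryloxymethyl carbon becomes C4.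

## Logic of the disconnections

19 to 18. The ten O–CH3 bonds on rings A, B, C and E are restored. The free dodecaphenol cannot be carried through base, peracid or organolithium chemistry, and methyl ethers come ready-made in 1, 2 and 9. The gain is that every earlier intermediate is a stable, chromatographable compound. The demand is one exhaustive Lewis-acid ether cleavage that leaves the four diaryl ether bonds intact, followed by isolation without air or base.

18 to 16 by way of 17. The ring-D bond C4–C5 is cut, between the carbon bearing the ring-E oxygen and a hydroxylated carbon. This retro-Claisen gives the open chain 17, whose ester and enol oxygen are then joined to the lactone of 16. C4 is the one ring-D carbon that is α both to an oxygen substituent and to a latent ketone, so it can act as an enolate carbon. Cutting here turns an arene with two crowded ether bonds into a heterocycle on which both ether bonds come from plain substitutions. Ring D disappears and nothing surplus is introduced, since 16 and 18 are isomers. The demand is that methoxide attack the lactone carbonyl and not C4, and that the less acidic enolate at C6 of 17 close the ring.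

16 to 15 and 8. The bond between pyrone C4 and the ring-C oxygen is cut. C4 of a 2-pyrone is a vinylogous acyl carbon, so a halide there is replaced by addition–elimination at a flat, unhindered carbon, which the di-ortho-substituted phenoxide of 8 can reach. The gain is convergence: a three-ring half and a one-ring pyrone half are made separately. The demand is a leaving group with a single electrophilic site and substitution at C4 that outruns reversible attack at C2 or C6.

15 to 14, 13, then 11 and 12; 11 to 9 and 10. The C–Br bond goes back to the C–OH of 14, the lactone O–C2 bond to the ester of 13, the C4–C5 bond of 13 to the γ-carbon of 12 and the acyl carbon of 11, and the O–CH2 bond of 11 to 9 and 10. These are the standard bonds of a triketide assembly, and the ring-E ether is made at the outset by SN2 on a primary carbon. The gain is that the whole pyrone half comes from three commercial compounds. The demand falls on the dianion acylation, where addition to the ester must outrun proton transfer and the acidic product must not consume the nucleophile.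

8 to 6 and then 5 and 2; 5 to 3 and then 1 and 2. The aryl C1–O ether bonds of rings C and B are cut on their unhindered side, and the hydroxyl of each newly added ring is traced back, through formates 7 and 4, to a formyl group. That formyl group, para to fluorine, makes the electron-rich ring an SNAr acceptor, and peracid afterwards turns it into exactly the hydroxyl, flanked by two methoxy groups, that the next ether bond needs. Both ether bonds of 8 thus come from the same two-step cycle, starting from 1 and two molecules of 2, without metal catalysis. The demand is SNAr by a crowded phenoxide at a moderately activated fluoride, and a peracid oxidation that takes the aldehyde faster than the electron-rich rings.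

## Other disconnections considered

Alternative 1: The cut goes through the terminal ring A at bonds C2–C3 and C5–C6. C3–C4–C5, with the ring-B oxygen on C4, comes from the aryloxymalonate A2, and C2–C1–C6 from dimethyl 3-oxopentanedioate A3. In the forward sense Mg(OMe)2 would let the two enolate carbons of A3 be acylated in turn by the two ester groups of A2, an intermolecular Claisen followed by a Dieckmann-type closure, to give the isophthalate A1. The two ester groups of A1 then have to go by hydrolysis and double decarboxylation before the methyl ethers are cleaved.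
- In favour: both nucleophilic carbons are doubly activated, which is closer to classical acylphloroglucinol chemistry than the singly activated enolate of the chosen step. The ring-B oxygen is attached to the three-carbon unit by O-alkylation of an unhindered phenoxide, whereas the chosen plan must bring a di-ortho-substituted phenoxide onto a pyrone. On these two points the alternative is the better.
- Against: A2 is a malonate, so base removes its own α-hydrogen first and both its ester groups then sit on an enolate and are poor acyl donors. The first C–C bond is intermolecular. The ring made is the terminal one, so the whole chain of rings B to E with three crowded ether bonds must be finished first. That chain grows in the direction in which each new hydroxyl must appear at C1, which the fluoroaldehyde cycle used for 8 cannot deliver unless the leaving group sits between two methoxy groups.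
- Comparison: the mechanisms are akin, both being magnesium-mediated Claisen chemistry ending in an aromatic phenoxide. Structurally A1 carries two surplus carbons, whereas 16 and 18 are isomers. In step count the alternative should be about equal in total but entirely linear, against a longest linear sequence of seven here.

Alternative 2: The cut goes through the central ring C at bonds C1–C6 and C2–C3. The ethynyl ether A5 of phenol 5 supplies C1 and C2, and the cyclobutenone A6 supplies C3 to C6 together with rings D and E. On heating, A6 should open (4π) to a vinylketene that adds to A5 in a [2+2] sense. The new cyclobutenone opens again, cutting the old C3–C6 bond, and the dienylketene closes (6π) and tautomerises to the phenol A4 (Danheiser benzannulation).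
- In favour: it is the most convergent plan (2 + 1 + 2 rings) and forms two skeletal bonds and a ring in one reagent-free step. No base or nucleophile is present, so no aryloxy exchange can occur, and the polarity of ketene and ynol ether places all four oxygens of ring C correctly. On convergence and on bonds formed in the key step it is better than the chosen plan. The mixed ethyl ether and phenol of ring C in A4 is no drawback, since the ethyl group falls in the final ether cleavage.
- Against: aryloxyalkynes are much less nucleophilic than the alkoxy- and siloxyalkynes on which this benzannulation rests, and the aryl group of A5 is di-ortho-substituted. A6 is a doubly oxygenated cyclobutenone (racemic at C4, which is immaterial) that should need high temperature to open and gives an electron-rich ketene poorly matched to A5. A5 and A6 each need two to three steps beyond their phenols, and the ring D–E phenol behind A6 requires an ether bond at a carbon flanked by two methoxy groups.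
- Comparison: both plans give the right oxygen pattern without surplus carbon. One is a thermal pericyclic cascade, the other an ionic Claisen closure with closer precedent for the substrate class. Step economy should be roughly equal, about twelve steps with a longest linear sequence near eight against eleven and seven.

Alternative 3: The cut goes through ring B at bonds C1–C6 and C2–C3. The ketene-acetal diene A8 supplies C3 to C6 with the ring-C oxygen on C4, and the ynoate A9 supplies C1 with the ring-A oxygen and C2 with an ester group. Thermal Diels–Alder addition followed by loss of methanol and of the silyl group from the adduct would give the salicylate A7.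
- In favour: regiochemistry follows from matching the nucleophilic diene terminus with the β-carbon of the ynoate, and aromatisation is spontaneous. The crowded ring-A oxygen enters on an sp carbon and not by substitution at a hindered aryl carbon. On this last point the alternative is the equal of the chosen plan, which also brings its hindered oxygens in at unhindered carbons.
- Against: A9 is a push–pull alkyne whose β-aryloxy group lowers its dienophilicity and whose di-ortho-methoxyaryl group crowds the reacting carbon. A8 is a tetra-oxygenated, hydrolytically labile ketene acetal that needs about three steps from a ring C–E phenol whose ether bonds again lie in the unfavourable growth direction. A7 carries a surplus ester at C2 that must be hydrolysed and decarboxylated.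
- Comparison: structurally one carbon too many against none; mechanistically a cycloaddition with a deactivated dienophile against an intramolecular Claisen closure. In step count it should be the longest of the four, about fourteen steps with a longest linear sequence near ten.

Key step: step 10

Remarks on the chemistry (assumption, corrections and design changes):
- Assumption: 4-fluoro-2,6-dimethoxybenzaldehyde (2) is treated as a purchasable building block.
- Correction: the open-chain intermediate 17 is the (2E)-isomer under the sequence rules. Its ester carbon and the ketone-bearing CH2 stay cis as in the pyrone, but the aryloxy group outranks that CH2, so a Z descriptor would not fit this geometry.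
- Leaving group: bromide is used on C4 of the pyrone rather than an arenesulfonate. A sulfonate offers the phenoxide a second electrophilic centre at sulfur and invites sulfonyl transfer; the bromide offers only C4.
- Route to 8: phenol 8 is grown by two cycles of SNAr on 2 and Baeyer–Villiger oxidation rather than by aryne insertions, whose silylaryl triflate precursors would each cost several extra steps.

## Steps

Step 1
Reactants: 1 2,4,6-trimethoxyphenol; 2 4-fluoro-2,6-dimethoxybenzaldehyde
Product: 3 2,6-dimethoxy-4-(2,4,6-trimethoxyphenoxy)benzaldehyde
Conditions: K2CO3, DMSO, 110 °C, Ar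
Reagents that add atoms: none
Why: Nucleophilic aromatic substitution (SNAr): the formyl group para to fluorine stabilises the Meisenheimer adduct, the two methoxy groups of 2 are meta to the reacting carbon and do not crowd it, and the phenoxide of 1 can only O-arylate because its ortho and para carbons are blocked.

Step 2
Reactants: 3 2,6-dimethoxy-4-(2,4,6-trimethoxyphenoxy)benzaldehyde
Product: 5 2,6-dimethoxy-4-(2,4,6-trimethoxyphenoxy)phenol, via aryl formate 4 (not isolated)
Conditions: mCPBA, CH2Cl2, 0 °C to rt; aq Na2SO3 wash; then K2CO3 (cat.), MeOH, rt
Reagents that add atoms: 3-chloroperoxybenzoic acid (mCPBA), OOC(=O)c1cccc(Cl)c1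
Why: Baeyer–Villiger (Dakin-type) oxidation: the aryl group of 3, with two ortho and one para oxygen donor, should migrate far faster than hydride, and the formate 4 is methanolysed by catalytic carbonate; one equivalent of peracid at 0 °C and reductive removal of any excess before base is added should spare ring A and the new hydroquinone monoether.

Step 3
Reactants: 5 2,6-dimethoxy-4-(2,4,6-trimethoxyphenoxy)phenol; 2 4-fluoro-2,6-dimethoxybenzaldehyde
Product: 6 4-[2,6-dimethoxy-4-(2,4,6-trimethoxyphenoxy)phenoxy]-2,6-dimethoxybenzaldehyde
Conditions: K2CO3, DMSO, 120 °C, Ar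
Reagents that add atoms: none
Why: The same SNAr as in step 1; the phenoxide of 5 has the same 2,6-dimethoxy surroundings as that of 1, and its para aryloxy group should change its nucleophilicity little.

Step 4
Reactants: 6 4-[2,6-dimethoxy-4-(2,4,6-trimethoxyphenoxy)phenoxy]-2,6-dimethoxybenzaldehyde
Product: 8 4-[2,6-dimethoxy-4-(2,4,6-trimethoxyphenoxy)phenoxy]-2,6-dimethoxyphenol, via aryl formate 7 (not isolated)
Conditions: mCPBA, CH2Cl2, 0 °C to rt; aq Na2SO3 wash; then K2CO3 (cat.), MeOH, rt
Reagents that add atoms: 3-chloroperoxybenzoic acid (mCPBA), OOC(=O)c1cccc(Cl)c1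
Why: Baeyer–Villiger oxidation as in step 2; the migrating ring again bears two ortho and one para oxygen donor, and the formate 7 is cleaved by mild methanolysis to the ring A–C phenol.

Step 5
Reactants: 9 3,4,5-trimethoxyphenol; 10 methyl bromoacetate
Product: 11 methyl 2-(3,4,5-trimethoxyphenoxy)acetate
Conditions: K2CO3, acetone, reflux
Reagents that add atoms: none
Why: Williamson ether synthesis: SN2 of the unhindered phenoxide of 9 on a primary α-bromo ester, which fixes the ring-E ether bond on the carbon that later becomes C4 of ring D.

Step 6
Reactants: 12 methyl acetoacetate; 11 methyl 2-(3,4,5-trimethoxyphenoxy)acetate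
Product: 13 methyl 3,5-dioxo-6-(3,4,5-trimethoxyphenoxy)hexanoate
Conditions: 12 (2.2 equiv), NaH then n-BuLi, THF, 0 °C; 11, −78 to 0 °C; aq HCl
Reagents that add atoms: none
Why: Huckin–Weiler acylation of a β-keto ester dianion: the γ-carbon of the dianion of 12 is the more nucleophilic site and attacks the activated α-aryloxy ester 11; the excess of dianion covers the proton taken up by the acidic product, and addition of 11 at −78 °C should favour attack on the ester carbonyl over proton abstraction from its CH2.

Step 7
Reactants: 13 methyl 3,5-dioxo-6-(3,4,5-trimethoxyphenoxy)hexanoate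
Product: 14 4-hydroxy-6-[(3,4,5-trimethoxyphenoxy)methyl]-2H-pyran-2-one
Conditions: DBU, toluene, 60 °C; then 1 M HCl
Reagents that add atoms: none
Why: Lactonisation of a 3,5-dioxo ester: the enol oxygen at C5 attacks the ester (6-exo-trig) with loss of methanol, and the acidic 4-hydroxy-2-pyrone is held as its amidinium salt, which pulls the equilibrium over; the mild amidine base does not generate the C6 carbanion needed for a competing carbocyclisation.

Step 8
Reactants: 14 4-hydroxy-6-[(3,4,5-trimethoxyphenoxy)methyl]-2H-pyran-2-one
Product: 15 4-bromo-6-[(3,4,5-trimethoxyphenoxy)methyl]-2H-pyran-2-one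
Conditions: n-Bu4NBr, P2O5, toluene, 100 °C
Reagents that add atoms: tetrabutylammonium bromide, CCCC[N+](CCCC)(CCCC)CCCC.[Br-]
Why: Deoxybromination of a vinylogous carboxylic acid, as established for 4-hydroxy-6-methyl-2-pyrone: P2O5 turns the 4-hydroxyl into a phosphate leaving group and bromide replaces it by addition–elimination at C4; no formylating species is present that could attack the electron-rich ring E.

Step 9
Reactants: 15 4-bromo-6-[(3,4,5-trimethoxyphenoxy)methyl]-2H-pyran-2-one; 8 4-[2,6-dimethoxy-4-(2,4,6-trimethoxyphenoxy)phenoxy]-2,6-dimethoxyphenol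
Product: 16 4-{4-[2,6-dimethoxy-4-(2,4,6-trimethoxyphenoxy)phenoxy]-2,6-dimethoxyphenoxy}-6-[(3,4,5-trimethoxyphenoxy)methyl]-2H-pyran-2-one
Conditions: K2CO3, DMF, 50 °C, Ar
Reagents that add atoms: none
Why: Addition–elimination at C4 of a 4-bromo-2-pyrone (vinylogous acyl substitution), the known way from phenols to 4-aryloxy-2-pyrones: the phenoxide of 8, though flanked by two methoxy groups, attacks a flat unencumbered carbon and bromide leaves irreversibly, whereas attack at C2 or C6 is reversible.

Step 10
Reactants: 16 4-{4-[2,6-dimethoxy-4-(2,4,6-trimethoxyphenoxy)phenoxy]-2,6-dimethoxyphenoxy}-6-[(3,4,5-trimethoxyphenoxy)methyl]-2H-pyran-2-one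
Product: 18 5-{4-[2,6-dimethoxy-4-(2,4,6-trimethoxyphenoxy)phenoxy]-2,6-dimethoxyphenoxy}-2-(3,4,5-trimethoxyphenoxy)benzene-1,3-diol, via open-chain (2E)-enoate 17 (not isolated)
Conditions: Mg(OMe)2, MeOH, reflux, Ar (sealed tube at 100 °C if closure is slow); then 1 M HCl
Reagents that add atoms: none
Why: Methoxide adds to the lactone carbonyl (C2) of 16 and the ring opens to the magnesium dienolate of 17, in which the ester and the ketone-bearing chain stay cis on the C2=C3 double bond (E descriptor) exactly as in the pyrone. Proton exchange in methanol gives access to the less populated enolate at C6, the carbon bearing the ring-E oxygen, which attacks the ester carbonyl in a Claisen (Dieckmann-type) condensation, a 6-(enolendo)-exo-trig closure that forms bond C4–C5 of ring D; loss of methoxide gives the diketo tautomer of 18, which enolises at once to the aromatic ring and is held as a magnesium phenoxide, so the methoxide taken up in 17 is released again and 18 is an isomer of 16. The closest known reaction type is the alkoxide-induced opening of 4-alkoxy-6-(2-oxoalkyl)-2-pyrones with Claisen reclosure to acylphloroglucinols, together with the related base-induced recyclisation of ring-opened 4-methoxy-6-methyl-2-pyrone to a phloroglucinol ether, in which a singly activated carbon closes; here the α-aryloxy group makes the C6 hydrogens distinctly more acidic than those of a plain methyl ketone. No stereocentre is formed. Two selectivities are needed: first, methoxide must attack C2 and not displace the aryloxide from C4, which should be secured by the two ortho methoxy groups of ring C that screen C4, by the higher electrophilicity of the lactone carbonyl and by the low concentration of free methoxide in a Mg(OMe)2 solution; second, the carbon–carbon bond must come from C6 and not from the more acidic C4, which is secured because a C4 carbanion could only form a four-membered ring and O-attack of the dienolate merely returns 16, so every unproductive path is reversible and only the C6 path ends irreversibly in an aromatic phenoxide.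

Step 11
Reactants: 18 5-{4-[2,6-dimethoxy-4-(2,4,6-trimethoxyphenoxy)phenoxy]-2,6-dimethoxyphenoxy}-2-(3,4,5-trimethoxyphenoxy)benzene-1,3-diol
Product: 19 5-{2,6-dihydroxy-4-[2,6-dihydroxy-4-[2,6-dihydroxy-4-(2,4,6-trihydroxyphenoxy)phenoxy]phenoxy]phenoxy}benzene-1,2,3-triol
Conditions: BBr3 (excess), CH2Cl2, −78 °C to rt; MeOH then H2O, under Ar
Reagents that add atoms: none
Why: Exhaustive Lewis-acid demethylation: BBr3 binds each methoxy oxygen and bromide removes the methyl group by SN2, while the diaryl ether bonds offer no alkyl carbon and should survive; the two free hydroxyls of 18 are only borylated, and an acidic, oxygen-free quench protects the pyrogallol-type ring E.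

## Compound list

1 | 2,4,6-trimethoxyphenol | COc1cc(OC)c(O)c(OC)c1 | starting material
2 | 4-fluoro-2,6-dimethoxybenzaldehyde | COc1cc(F)cc(OC)c1C=O | starting material
3 | 2,6-dimethoxy-4-(2,4,6-trimethoxyphenoxy)benzaldehyde | COc1cc(OC)c(Oc2cc(OC)c(C=O)c(OC)c2)c(OC)c1 | intermediate
4 | 2,6-dimethoxy-4-(2,4,6-trimethoxyphenoxy)phenyl formate | COc1cc(OC)c(Oc2cc(OC)c(OC=O)c(OC)c2)c(OC)c1 | intermediate (not isolated)
5 | 2,6-dimethoxy-4-(2,4,6-trimethoxyphenoxy)phenol | COc1cc(OC)c(Oc2cc(OC)c(O)c(OC)c2)c(OC)c1 | intermediate
6 | 4-[2,6-dimethoxy-4-(2,4,6-trimethoxyphenoxy)phenoxy]-2,6-dimethoxybenzaldehyde | COc1cc(OC)c(Oc2cc(OC)c(Oc3cc(OC)c(C=O)c(OC)c3)c(OC)c2)c(OC)c1 | intermediate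
7 | 4-[2,6-dimethoxy-4-(2,4,6-trimethoxyphenoxy)phenoxy]-2,6-dimethoxyphenyl formate | COc1cc(OC)c(Oc2cc(OC)c(Oc3cc(OC)c(OC=O)c(OC)c3)c(OC)c2)c(OC)c1 | intermediate (not isolated)
8 | 4-[2,6-dimethoxy-4-(2,4,6-trimethoxyphenoxy)phenoxy]-2,6-dimethoxyphenol | COc1cc(OC)c(Oc2cc(OC)c(Oc3cc(OC)c(O)c(OC)c3)c(OC)c2)c(OC)c1 | intermediate
9 | 3,4,5-trimethoxyphenol | COc1cc(O)cc(OC)c1OC | starting material
10 | methyl bromoacetate | COC(=O)CBr | starting material
11 | methyl 2-(3,4,5-trimethoxyphenoxy)acetate | COC(=O)COc1cc(OC)c(OC)c(OC)c1 | intermediate
12 | methyl acetoacetate | CC(=O)CC(=O)OC | starting material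
13 | methyl 3,5-dioxo-6-(3,4,5-trimethoxyphenoxy)hexanoate | COC(=O)CC(=O)CC(=O)COc1cc(OC)c(OC)c(OC)c1 | intermediate
14 | 4-hydroxy-6-[(3,4,5-trimethoxyphenoxy)methyl]-2H-pyran-2-one | O=C1C=C(O)C=C(COc2cc(OC)c(OC)c(OC)c2)O1 | intermediate
15 | 4-bromo-6-[(3,4,5-trimethoxyphenoxy)methyl]-2H-pyran-2-one | O=C1C=C(Br)C=C(COc2cc(OC)c(OC)c(OC)c2)O1 | intermediate
16 | 4-{4-[2,6-dimethoxy-4-(2,4,6-trimethoxyphenoxy)phenoxy]-2,6-dimethoxyphenoxy}-6-[(3,4,5-trimethoxyphenoxy)methyl]-2H-pyran-2-one | O=C1C=C(Oc2c(OC)cc(Oc3c(OC)cc(Oc4c(OC)cc(OC)cc4OC)cc3OC)cc2OC)C=C(COc5cc(OC)c(OC)c(OC)c5)O1 | intermediate (precursor of the key step)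
17 | methyl (2E)-3-{4-[2,6-dimethoxy-4-(2,4,6-trimethoxyphenoxy)phenoxy]-2,6-dimethoxyphenoxy}-5-oxo-6-(3,4,5-trimethoxyphenoxy)hex-2-enoate | COC(=O)/C=C(\CC(=O)COc1cc(OC)c(OC)c(OC)c1)Oc2c(OC)cc(Oc3c(OC)cc(Oc4c(OC)cc(OC)cc4OC)cc3OC)cc2OC | intermediate (not isolated)
18 | 5-{4-[2,6-dimethoxy-4-(2,4,6-trimethoxyphenoxy)phenoxy]-2,6-dimethoxyphenoxy}-2-(3,4,5-trimethoxyphenoxy)benzene-1,3-diol | Oc1cc(Oc2c(OC)cc(Oc3c(OC)cc(Oc4c(OC)cc(OC)cc4OC)cc3OC)cc2OC)cc(O)c1Oc5cc(OC)c(OC)c(OC)c5 | intermediate (product of the key step)
19 | 5-{2,6-dihydroxy-4-[2,6-dihydroxy-4-[2,6-dihydroxy-4-(2,4,6-trihydroxyphenoxy)phenoxy]phenoxy]phenoxy}benzene-1,2,3-triol | Oc1cc(O)c(Oc2cc(O)c(Oc3cc(O)c(Oc4cc(O)c(Oc5cc(O)c(O)c(O)c5)c(O)c4)c(O)c3)c(O)c2)c(O)c1 | target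

## Step count and least certain steps

Total: 11 steps (nine to the precursor 16, the key step, one deprotection). Longest linear sequence: 7 steps (steps 1, 2, 3, 4, 9, 10, 11; the branch through steps 5 to 8 is equally long).

Step 10 (key step). The ring opening should be easy; the closure is what is most likely to fail. The dominant anion of 17 is the conjugated dienolate formed by deprotonation at C4, in which the ester is deactivated, and the C6 enolate that has to react is singly activated and thinly populated in methanol. The reaction may therefore stall at the open-chain stage, and prolonged heating may allow methoxide exchange at C4 with loss of the ring A–C phenoxide. The fallback abandons the ring construction for ring D, sets out from 8 and rejoins at 19. A third SNAr with 2 (K2CO3, DMSO, 120 °C) should give 4-{4-[2,6-dimethoxy-4-(2,4,6-trimethoxyphenoxy)phenoxy]-2,6-dimethoxyphenoxy}-2,6-dimethoxybenzaldehyde F1. mCPBA should convert it into the corresponding aryl formate F2, and catalytic K2CO3 in MeOH should release the ring A–D phenol F3. Ullmann coupling of F3 with commercial 5-bromo-1,2,3-trimethoxybenzene (CuI, picolinic acid, K3PO4, DMSO, 100 °C) should give the dodecamethyl ether of the target F4. BBr3 under the conditions of step 11 should then give 19.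

Step 9. Addition of the di-ortho-substituted phenoxide at C4 may be slow enough for ring opening by attack at C2 or C6, or base-induced decay of the bromopyrone, to take over. The fallback forms the crowded C–O bond before the chain exists, sets out from 8 and rejoins at 17. Oxa-Michael addition of 8 to methyl but-2-ynoate (Cs2CO3, DMF, 60 °C) should give methyl (2E)-3-{4-[2,6-dimethoxy-4-(2,4,6-trimethoxyphenoxy)phenoxy]-2,6-dimethoxyphenoxy}but-2-enoate F5. Deprotonation of its γ-methyl group with LiN(i-Pr)2 (THF, −78 °C, two equivalents of the dienolate) and γ-acylation with 11, in the manner of the γ-selective reactions of β-alkoxycrotonate dienolates, should give 17, the open-chain intermediate of step 10. This is carried on to 18 under the conditions of step 10; any 16 formed by lactonisation on work-up converges on the same product, and steps 6 to 8 fall away.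

Step 6. Proton transfer from the acidic CH2 of the α-aryloxy ester to the dianion, and quenching of the dianion by the product, may leave much of 11 unreacted. The fallback sets out from 11 and rejoins at 14. Aminolysis of 11 with N,O-dimethylhydroxylamine hydrochloride and i-PrMgCl (THF, −20 °C) should give N-methoxy-N-methyl-2-(3,4,5-trimethoxyphenoxy)acetamide F6. The lithium dienolate of commercial 2,2,6-trimethyl-4H-1,3-dioxin-4-one (LiN(i-Pr)2, THF, −78 °C) should be acylated by F6 at its γ-carbon to give 2,2-dimethyl-6-[2-oxo-3-(3,4,5-trimethoxyphenoxy)propyl]-4H-1,3-dioxin-4-one F7. Heating F7 in toluene at 110 °C should expel acetone by retro-[4+2] and the acylketene should be trapped by the enolised ketone oxygen to give 14 directly.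

Step 3. The fluoride of 2 is activated only by a formyl group whose acceptor strength is lowered by two ortho methoxy donors, and the nucleophile is crowded, so substitution may be incomplete; long heating then exposes the aldehyde and the phenoxide to degradation. Step 1 shares this risk but uses the cheap phenol 1. The fallback replaces SNAr and oxidation by a copper-catalysed coupling, sets out from 5 and rejoins at 8. 2-(Benzyloxy)-5-bromo-1,3-dimethoxybenzene F8 is made from commercial 4-bromo-2,6-dimethoxyphenol with benzyl bromide and K2CO3. Ullmann coupling of 5 with F8 (CuI, picolinic acid, K3PO4, DMSO, 100 °C) should give 2-(benzyloxy)-5-[2,6-dimethoxy-4-(2,4,6-trimethoxyphenoxy)phenoxy]-1,3-dimethoxybenzene F9. Hydrogenolysis (H2, Pd/C, EtOAc) should give 8, and step 4 is not needed.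

Step 11. Cleavage of ten ethers may stop short once partly demethylated aryl borates precipitate, and the free dodecaphenol may be lost to oxidation during isolation and chromatography. The fallback isolates the product through a stable derivative, sets out from 18 and rejoins at 19. After the BBr3 treatment and methanol quench the crude material is evaporated and acetylated at once (Ac2O, pyridine, DMAP) to the dodecaacetate of the target F10. F10 can be chromatographed and separated from partly methylated material, which is returned to BBr3. Acid-catalysed methanolysis of F10 (HCl generated from AcCl in MeOH, Ar, rt) should release 19 without exposure to base.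

## Further compounds

F1 | step 10 | 4-{4-[2,6-dimethoxy-4-(2,4,6-trimethoxyphenoxy)phenoxy]-2,6-dimethoxyphenoxy}-2,6-dimethoxybenzaldehyde | COc1cc(OC)c(Oc2cc(OC)c(Oc3cc(OC)c(Oc4cc(OC)c(C=O)c(OC)c4)c(OC)c3)c(OC)c2)c(OC)c1
F2 | step 10 | 4-{4-[2,6-dimethoxy-4-(2,4,6-trimethoxyphenoxy)phenoxy]-2,6-dimethoxyphenoxy}-2,6-dimethoxyphenyl formate | COc1cc(OC)c(Oc2cc(OC)c(Oc3cc(OC)c(Oc4cc(OC)c(OC=O)c(OC)c4)c(OC)c3)c(OC)c2)c(OC)c1
F3 | step 10 | 4-{4-[2,6-dimethoxy-4-(2,4,6-trimethoxyphenoxy)phenoxy]-2,6-dimethoxyphenoxy}-2,6-dimethoxyphenol | COc1cc(OC)c(Oc2cc(OC)c(Oc3cc(OC)c(Oc4cc(OC)c(O)c(OC)c4)c(OC)c3)c(OC)c2)c(OC)c1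
F4 | step 10 | 5-{4-[4-[2,6-dimethoxy-4-(2,4,6-trimethoxyphenoxy)phenoxy]-2,6-dimethoxyphenoxy]-2,6-dimethoxyphenoxy}-1,2,3-trimethoxybenzene (dodecamethyl ether of 19) | COc1cc(OC)c(Oc2cc(OC)c(Oc3cc(OC)c(Oc4cc(OC)c(Oc5cc(OC)c(OC)c(OC)c5)c(OC)c4)c(OC)c3)c(OC)c2)c(OC)c1
F5 | step 9 | methyl (2E)-3-{4-[2,6-dimethoxy-4-(2,4,6-trimethoxyphenoxy)phenoxy]-2,6-dimethoxyphenoxy}but-2-enoate | COC(=O)/C=C(\C)Oc1c(OC)cc(Oc2c(OC)cc(Oc3c(OC)cc(OC)cc3OC)cc2OC)cc1OC
F6 | step 6 | N-methoxy-N-methyl-2-(3,4,5-trimethoxyphenoxy)acetamide | CON(C)C(=O)COc1cc(OC)c(OC)c(OC)c1
F7 | step 6 | 2,2-dimethyl-6-[2-oxo-3-(3,4,5-trimethoxyphenoxy)propyl]-4H-1,3-dioxin-4-one | CC1(C)OC(=O)C=C(CC(=O)COc2cc(OC)c(OC)c(OC)c2)O1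
F8 | step 3 | 2-(benzyloxy)-5-bromo-1,3-dimethoxybenzene | COc1cc(Br)cc(OC)c1OCc2ccccc2
F9 | step 3 | 2-(benzyloxy)-5-[2,6-dimethoxy-4-(2,4,6-trimethoxyphenoxy)phenoxy]-1,3-dimethoxybenzene | COc1cc(OC)c(Oc2cc(OC)c(Oc3cc(OC)c(OCc4ccccc4)c(OC)c3)c(OC)c2)c(OC)c1
F10 | step 11 | dodecaacetate of 19 (all twelve hydroxyls acetylated) | CC(=O)Oc1cc(OC(C)=O)c(Oc2cc(OC(C)=O)c(Oc3cc(OC(C)=O)c(Oc4cc(OC(C)=O)c(Oc5cc(OC(C)=O)c(OC(C)=O)c(OC(C)=O)c5)c(OC(C)=O)c4)c(OC(C)=O)c3)c(OC(C)=O)c2)c(OC(C)=O)c1
A1 | alternative 1 | dimethyl 5-{3,5-dimethoxy-4-[3,5-dimethoxy-4-[3,5-dimethoxy-4-(3,4,5-trimethoxyphenoxy)phenoxy]phenoxy]phenoxy}-2,4,6-trihydroxybenzene-1,3-dicarboxylate | COC(=O)c1c(O)c(Oc2cc(OC)c(Oc3cc(OC)c(Oc4cc(OC)c(Oc5cc(OC)c(OC)c(OC)c5)c(OC)c4)c(OC)c3)c(OC)c2)c(O)c(C(=O)OC)c1O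
A2 | alternative 1 | dimethyl 2-{3,5-dimethoxy-4-[3,5-dimethoxy-4-[3,5-dimethoxy-4-(3,4,5-trimethoxyphenoxy)phenoxy]phenoxy]phenoxy}propanedioate | COC(=O)C(Oc1cc(OC)c(Oc2cc(OC)c(Oc3cc(OC)c(Oc4cc(OC)c(OC)c(OC)c4)c(OC)c3)c(OC)c2)c(OC)c1)C(=O)OC
A3 | alternative 1 | dimethyl 3-oxopentanedioate | COC(=O)CC(=O)CC(=O)OC
A4 | alternative 2 | 5-[2,6-dimethoxy-4-(2,4,6-trimethoxyphenoxy)phenoxy]-2-[3,5-dimethoxy-4-(3,4,5-trimethoxyphenoxy)phenoxy]-3-ethoxyphenol | Oc1cc(Oc2c(OC)cc(Oc3c(OC)cc(OC)cc3OC)cc2OC)cc(OCC)c1Oc4cc(OC)c(Oc5cc(OC)c(OC)c(OC)c5)c(OC)c4
A5 | alternative 2 | 2-(ethynyloxy)-1,3-dimethoxy-5-(2,4,6-trimethoxyphenoxy)benzene | C#COc1c(OC)cc(Oc2c(OC)cc(OC)cc2OC)cc1OC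
A6 | alternative 2 | 4-[3,5-dimethoxy-4-(3,4,5-trimethoxyphenoxy)phenoxy]-3-ethoxycyclobut-2-en-1-one (racemic) | O=C1C=C(OCC)C1Oc2cc(OC)c(Oc3cc(OC)c(OC)c(OC)c3)c(OC)c2
A7 | alternative 3 | methyl 3-{3,5-dimethoxy-4-[3,5-dimethoxy-4-(3,4,5-trimethoxyphenoxy)phenoxy]phenoxy}-2-hydroxy-4-methoxy-6-(2,4,6-trimethoxyphenoxy)benzoate | COC(=O)c1c(O)c(Oc2cc(OC)c(Oc3cc(OC)c(Oc4cc(OC)c(OC)c(OC)c4)c(OC)c3)c(OC)c2)c(OC)cc1Oc5c(OC)cc(OC)cc5OC
A8 | alternative 3 | {[2-{3,5-dimethoxy-4-[3,5-dimethoxy-4-(3,4,5-trimethoxyphenoxy)phenoxy]phenoxy}-1,3-dimethoxybuta-1,3-dien-1-yl]oxy}trimethylsilane (either ketene-acetal geometry) | C=C(OC)C(Oc1cc(OC)c(Oc2cc(OC)c(Oc3cc(OC)c(OC)c(OC)c3)c(OC)c2)c(OC)c1)=C(OC)O[Si](C)(C)C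
A9 | alternative 3 | methyl 3-(2,4,6-trimethoxyphenoxy)prop-2-ynoate | COC(=O)C#COc1c(OC)cc(OC)cc1OC
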